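Ring B is opened at C8–C9. C9 is a tertiary alcohol flanked by the quaternary C10 and by C8, which carries the C17 methyl; a removable carbonyl at C7 therefore makes C8–C9 the bond of a β-hydroxy ketone. SmI2 converts a C8 bromo ketone into a regiodefined enolate that adds to the C9 ketone, closing ring B and setting C8 and C9 in one operation. The precursor is a ring A cyclohexane whose trans arms at C10 (ketone bearing the 2-silylfuran side chain, the masked butenolide) and C5 (3-bromo-2-oxobutyl) come from iridium-catalysed tert-prenylation, cross-metathesis and an enamine Michael closure.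

Key step: step 14

Remark: locants written as C1–C20 are labdane positions (ring A = C1–C5 and C10, ring B = C5–C10, side chain C11–C16); locants inside systematic names follow those names.

Assumption: the SEGPHOS antipode in step 3 is the one that delivers the (S)-carbinol, written here as (S)-SEGPHOS by analogy with related iridium tert-prenylations; the sense is to be confirmed on compound 6 (Mosher esters) and the antipode exchanged if necessary.

Step 1
Reactants: 1 2-methylpent-4-enal (racemic)
Product: 2 2-(pent-4-en-2-yl)-1,3-dioxolane (racemic)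
Conditions: HOCH2CH2OH, p-TsOH·H2O (catalytic), toluene, reflux, Dean–Stark
Reagents that add atoms: ethylene glycol, OCCO
Why: Acid-catalysed acetalisation with azeotropic removal of water masks the aldehyde (the later Michael donor) for steps 2–5; the adjacent stereocentre (future C10) can stay racemic because it is erased and reset in step 7.

Step 2
Reactants: 2 2-(pent-4-en-2-yl)-1,3-dioxolane
Product: 4 4-(1,3-dioxolan-2-yl)pentan-1-ol (racemic), via B-alkyl-9-BBN adduct 3 (not isolated)
Conditions: 9-BBN, THF, 0 °C → rt; then NaOH, H2O2, 0 °C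
Reagents that add atoms: hydrogen peroxide, OO
Why: Anti-Markovnikov hydroboration–oxidation of the monosubstituted alkene gives the primary alcohol (future C3) without touching the acetal; no stereocentre is formed.

Step 3
Reactants: 4 4-(1,3-dioxolan-2-yl)pentan-1-ol; 5 3-methylbuta-1,2-diene
Product: 6 (4S)-7-(1,3-dioxolan-2-yl)-3,3-dimethyloct-1-en-4-ol (epimers at the acetal-bearing CH)
Conditions: preformed catalyst from [Ir(cod)Cl]2, (S)-SEGPHOS, 4-cyano-3-nitrobenzoic acid, allyl acetate and Cs2CO3 (5 mol % Ir), 5 (3 equiv), toluene, 60 °C, sealed tube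
Reagents that add atoms: none
Why: Iridium-catalysed hydrogen auto-transfer tert-prenylation of a primary alcohol: the catalyst borrows hydrogen from the carbinol carbon, hydrometalates the allene and delivers the 1,1-dimethylallyl group through its substituted terminus to one carbonyl face, so the chiral bisphosphine sets the (S)-carbinol (C3) next to the new gem-dimethyl carbon (C4) and vinyl group.

Step 4
Reactants: 6 (4S)-7-(1,3-dioxolan-2-yl)-3,3-dimethyloct-1-en-4-ol
Product: 7 tert-butyl{[(4S)-7-(1,3-dioxolan-2-yl)-3,3-dimethyloct-1-en-4-yl]oxy}dimethylsilane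
Conditions: TBSCl, imidazole, DMAP (catalytic), DMF, 50 °C
Reagents that add atoms: tert-butyldimethylsilyl chloride, CC(C)(C)[Si](C)(C)Cl
Why: Imidazole-promoted silylation protects the C3 hydroxyl for the organometallic and amide-base steps; the chloride is used instead of a silyl triflate so that the dioxolane is not activated, and no stereocentre is affected.

Step 5
Reactants: 7 silyl ether from step 4; 8 pent-1-en-3-one
Product: 9 (E,7S)-7-[(tert-butyldimethylsilyl)oxy]-10-(1,3-dioxolan-2-yl)-6,6-dimethylundec-4-en-3-one
Conditions: second-generation Hoveyda–Grubbs catalyst (10 mol %), 8 (5 equiv), CH2Cl2, 40 °C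
Reagents that add atoms: none
Why: Olefin cross-metathesis: the vinyl group beside the quaternary carbon cannot homodimerise and the electron-poor enone does so only slowly, so the cross product should dominate and form as the conjugated E isomer.

Step 6
Reactants: 9 enone acetal from step 5
Product: 10 (E,5S)-5-[(tert-butyldimethylsilyl)oxy]-2,6,6-trimethyl-9-oxoundec-7-enal (C2 epimers)
Conditions: p-TsOH·H2O (catalytic), acetone/H2O, rt
Reagents that add atoms: water, O
Why: Mild acid-catalysed acetal hydrolysis (transacetalisation to acetone) frees the α-branched aldehyde while the hindered secondary silyl ether and the enone survive.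

Step 7
Reactants: 10 formyl enone from step 6
Product: 12 (1S,2S,4S)-4-[(tert-butyldimethylsilyl)oxy]-1,3,3-trimethyl-2-(2-oxobutyl)cyclohexane-1-carbaldehyde, via pyrrolidine enamine 11 (not isolated)
Conditions: pyrrolidine (20 mol %), PhCO2H (20 mol %), CH2Cl2, 0 °C → rt, stopped at full conversion of 10
Reagents that add atoms: none
Why: Intramolecular Stork-type enamine Michael addition (6-exo-trig): the enamine carbon (C10, its old configuration erased) attacks C5 of the E-enone through a chair in which the C3 silyloxy group and the enone arm are equatorial and the bulkier enamine arm turns away from the C4 gem-dimethyl group, which should set C5 (H α) and the quaternary C10 (CH3 β, formyl equatorial) with the two arms trans.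

Step 8
Reactants: 13 3-bromofuran
Product: 15 3-bromo-2-(trimethylsilyl)furan, via 3-bromo-2-lithiofuran 14 (not isolated)
Conditions: LiN(i-Pr)2, THF, −78 °C; then TMSCl, −78 °C → rt
Reagents that add atoms: chlorotrimethylsilane, C[Si](C)(C)Cl
Why: Directed deprotonation at furan C2 (flanked by the ring oxygen and acidified by bromine) with a non-nucleophilic amide avoids halogen–metal exchange, and silylation installs the group that later fixes the position of the lactone carbonyl.

Step 9
Reactants: 15 3-bromo-2-(trimethylsilyl)furan; 16 oxirane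
Product: 18 2-[2-(trimethylsilyl)furan-3-yl]ethan-1-ol, via 3-lithio-2-(trimethylsilyl)furan 17 (not isolated)
Conditions: n-BuLi, Et2O, −78 °C; then 16, BF3·OEt2, −78 °C
Reagents that add atoms: none
Why: Bromine–lithium exchange followed by Lewis-acid-assisted epoxide opening adds the two-carbon C11–C12 unit at −78 °C, before the 3-furyllithium can isomerise.

Step 10
Reactants: 18 2-[2-(trimethylsilyl)furan-3-yl]ethan-1-ol
Product: 19 3-(2-bromoethyl)-2-(trimethylsilyl)furan
Conditions: CBr4, PPh3, imidazole, CH2Cl2, 0 °C
Reagents that add atoms: carbon tetrabromide, BrC(Br)(Br)Br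
Why: Appel bromination of the primary alcohol under buffered, essentially neutral conditions keeps the acid-labile furyl–silicon bond.

Step 11
Reactants: 12 ring A keto aldehyde from step 7; 19 3-(2-bromoethyl)-2-(trimethylsilyl)furan
Product: 22 1-[(1S,2S,4S)-4-(tert-butyldimethylsilyloxy)-1,3,3-trimethyl-2-(2-oxobutyl)cyclohexyl]-3-[2-(trimethylsilyl)furan-3-yl]propan-1-ol (C9 carbinol epimers), via alkylmagnesium bromide 20 (not isolated), via alkylmanganese chloride 21 (not isolated)
Conditions: 19, Mg, THF, rt; MnCl2·2LiCl, THF, −30 °C; then 12, −30 → 0 °C; aqueous NH4Cl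
Reagents that add atoms: none
Why: Chemoselective 1,2-addition of an alkylmanganese halide to an aldehyde in the presence of a ketone: transmetalating the Grignard reagent gives a weakly basic nucleophile that should add to the non-enolisable C9 aldehyde and spare the C7 ethyl ketone; the C9 carbinol epimers are both carried on because step 13 oxidises this centre.

Step 12
Reactants: 22 hydroxy ketone from step 11
Product: 25 1-[(1S,2S,4S)-2-(3-bromo-2-oxobutyl)-4-(tert-butyldimethylsilyloxy)-1,3,3-trimethylcyclohexyl]-3-[2-(trimethylsilyl)furan-3-yl]propan-1-ol (mixture of C8/C9 epimers), via disilylated enol ether 23 (not isolated), via silylated bromo ketone 24 (not isolated)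
Conditions: TMSCl (4 equiv), then LiN(i-Pr)2 (2.2 equiv), THF, −78 → −40 °C; pentane, filtration; NBS (1.05 equiv), NaHCO3, THF, −78 °C; then 1 M HCl, THF, 0 °C
Reagents that add atoms: N-bromosuccinimide, O=C1CCC(=O)N1Br
Why: Regiodefined α-bromination through a kinetically formed silyl enol ether: with C9 still a carbinol (so C11 is not acidic) and TMSCl present from the start, the C9 alkoxide is silylated, any hemiketal alkoxide drains through the open form, and the amide base removes the open C8 proton of the ethyl ketone in preference to the C6 protons shielded by C5 and its two quaternary neighbours to give 23, NBS at −78 °C should brominate the enol ether far faster than the silylfuran to give 24, and brief dilute acid frees the C9 hydroxyl while the hindered tert-butyldimethylsilyl ether and the furyl–silicon bond persist; both C8 bromide epimers are used.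

Step 13
Reactants: 25 bromo hydroxy ketone from step 12
Product: 26 1-[(1S,2S,4S)-2-(3-bromo-2-oxobutyl)-4-(tert-butyldimethylsilyloxy)-1,3,3-trimethylcyclohexyl]-3-[2-(trimethylsilyl)furan-3-yl]propan-1-one (C8 epimers)
Conditions: Dess–Martin periodinane, NaHCO3, CH2Cl2, 0 °C → rt
Reagents that add atoms: none
Why: Dess–Martin oxidation of the hindered secondary C9 carbinol under buffered, non-basic conditions converges both carbinol epimers (and any hemiketal form) on the diketone without disturbing the α-bromo ketone, silylfuran or silyl ether.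

Step 14
Reactants: 26 ring A bromo diketone from step 13
Product: 28 3β-(tert-butyldimethylsilyloxy)-9α-hydroxy-16-(trimethylsilyl)-15,16-epoxylabda-13(16),14-dien-7-one (5α-H; 8β-H; 10β-CH3), via samarium enolate 27 (not isolated)
Conditions: SmI2 (0.1 M in THF, 2.5 equiv), THF, −78 °C, slow addition of 26; then saturated aqueous NH4Cl
Reagents that add atoms: none
Why: Two electrons from SmI2 break the C8–Br bond of either epimer and leave a trivalent samarium enolate confined to C7–C8 (27), the closest known reaction type being the samarium diiodide promoted intramolecular Reformatsky-type aldol of α-halo ketones with ketones. Ring B is closed by 6-(enolendo)-exo-trig attack of C8 on the C9 carbonyl in a chair fused to ring A, whose C5 and C10 centres hold the two arms trans-diequatorial. C9 is controlled by the metal, which can bind the enolate oxygen and the C9 carbonyl oxygen at once only when the C9–O bond is axial (α), so the furylethyl chain goes equatorial (β) as in the target. C8 is controlled by the same chair and by thermodynamics: the centre stays enolisable next to the C7 ketone, so the methyl group should settle equatorial (α) whichever bromide epimer or enolate geometry is involved. The step needs regioselectivity (C8, not C6 or C11, as nucleophile) and chemoselectivity (no ketyl formation at C7 or C9), secured by making the enolate from the halide instead of with base and by the much easier reduction of the α-bromo ketone than of dialkyl ketones at −78 °C without HMPA.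

Step 15
Reactants: 28 aldol product from step 14
Product: 29 3β-(tert-butyldimethylsilyloxy)-16-(trimethylsilyl)-15,16-epoxylabda-13(16),14-diene-7β,9α-diol
Conditions: Me4NBH(OAc)3, MeCN/AcOH, −30 °C
Reagents that add atoms: none
Why: Hydroxyl-directed (Evans–Saksena) reduction: the axial C9 hydroxyl binds the triacetoxyborohydride and delivers hydride to the α face of C7, which should give the equatorial 7β alcohol anti to the 9α hydroxyl, an arrangement that cannot form a cyclic thionocarbonate in step 16; C7 loses its oxygen in step 17.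

Step 16
Reactants: 29 diol from step 15
Product: 30 O-phenyl thionocarbonate of 29 at the C7 oxygen
Conditions: PhOC(S)Cl, pyridine, DMAP (catalytic), CH2Cl2, rt
Reagents that add atoms: O-phenyl chlorothionoformate, S=C(Cl)Oc1ccccc1
Why: Selective thioacylation of the secondary C7 hydroxyl (the tertiary C9 hydroxyl between C8 and C10 is too hindered) prepares the Barton–McCombie substrate without touching a stereocentre.

Step 17
Reactants: 30 thionocarbonate from step 16
Product: 31 3β-(tert-butyldimethylsilyloxy)-16-(trimethylsilyl)-15,16-epoxylabda-13(16),14-dien-9α-ol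
Conditions: Bu3SnH, AIBN (catalytic), toluene, 100 °C
Reagents that add atoms: none
Why: Barton–McCombie deoxygenation: stannyl radical addition to the thiocarbonyl, β-scission to the secondary C7 radical and hydrogen transfer remove the temporary oxygen; the C9 hydroxyl does not sit on a carbon adjacent to the radical, so it cannot be expelled, and the silylfuran is inert to tin radicals.

Step 18
Reactants: 31 silylfuran from step 17
Product: 33 3β-(tert-butyldimethylsilyloxy)-9α-hydroxylabd-13-en-16,15-olide, via nonconjugated butenolide 32 (not isolated)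
Conditions: CH3CO3H (about 35% in AcOH, 1.5 equiv), NaOAc, CH2Cl2, 0 °C → rt; then Et3N, rt
Reagents that add atoms: peracetic acid, CC(=O)OO
Why: Peracid oxidation of a 2-trimethylsilylfuran to a butenolide: epoxidation of the silyl-bearing furan double bond and loss of silicon place the lactone carbonyl on the formerly silylated carbon (C16) and give the β,γ-unsaturated lactone 32, which Et3N conjugates to the Δ13 butenolide; with the C7 ketone already gone no Baeyer–Villiger pathway exists.

Step 19
Reactants: 33 silyl ether from step 18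
Product: 34 3β,9α-dihydroxylabd-13-en-16,15-olide
Conditions: aqueous HF (48%), MeCN, rt
Reagents that add atoms: none
Why: Acidic fluoride cleavage of the hindered secondary silyl ether is non-basic, so the butenolide is neither isomerised nor opened and the tertiary carbinol stays in place.

Step 20
Reactants: 34 diol from step 19
Product: 35 3β-acetoxy-9α-hydroxylabd-13-en-16,15-olide (target)
Conditions: Ac2O, pyridine, DMAP (catalytic), CH2Cl2, rt
Reagents that add atoms: acetic anhydride, CC(=O)OC(C)=O
Why: DMAP-catalysed acetylation of the equatorial secondary C3 hydroxyl; the axial tertiary C9 hydroxyl should not acylate under these conditions.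

Compound list

1 | 2-methylpent-4-enal (racemic) | C=CCC(C)C=O | starting material
2 | 2-(pent-4-en-2-yl)-1,3-dioxolane (racemic) | C=CCC(C)C1OCCO1 | intermediate
3 | 9-[4-(1,3-dioxolan-2-yl)pentyl]-9-borabicyclo[3.3.1]nonane | CC(CCCB1C2CCCC1CCC2)C1OCCO1 | intermediate
4 | 4-(1,3-dioxolan-2-yl)pentan-1-ol (racemic) | OCCCC(C)C1OCCO1 | intermediate
5 | 3-methylbuta-1,2-diene | CC(C)=C=C | starting material
6 | (4S)-7-(1,3-dioxolan-2-yl)-3,3-dimethyloct-1-en-4-ol (C7 epimers) | C=CC(C)(C)[C@@H](O)CCC(C)C1OCCO1 | intermediate
7 | tert-butyl{[(4S)-7-(1,3-dioxolan-2-yl)-3,3-dimethyloct-1-en-4-yl]oxy}dimethylsilane | C=CC(C)(C)[C@@H](O[Si](C)(C)C(C)(C)C)CCC(C)C1OCCO1 | intermediate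
8 | pent-1-en-3-one | CCC(=O)C=C | starting material
9 | (E,7S)-7-[(tert-butyldimethylsilyl)oxy]-10-(1,3-dioxolan-2-yl)-6,6-dimethylundec-4-en-3-one | CCC(=O)/C=C/C(C)(C)[C@@H](O[Si](C)(C)C(C)(C)C)CCC(C)C1OCCO1 | intermediate
10 | (E,5S)-5-[(tert-butyldimethylsilyl)oxy]-2,6,6-trimethyl-9-oxoundec-7-enal (C2 epimers) | CCC(=O)/C=C/C(C)(C)[C@@H](O[Si](C)(C)C(C)(C)C)CCC(C)C=O | intermediate
11 | pyrrolidine enamine of 10 (1-pyrrolidinyl group on the former formyl carbon, C=C to the methyl-bearing carbon) | CCC(=O)/C=C/C(C)(C)[C@@H](O[Si](C)(C)C(C)(C)C)CCC(C)=CN1CCCC1 | intermediate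
12 | (1S,2S,4S)-4-[(tert-butyldimethylsilyl)oxy]-1,3,3-trimethyl-2-(2-oxobutyl)cyclohexane-1-carbaldehyde (3β-OTBS, 5α-H, 10β-CH3) | CC(C)(C)[Si](C)(C)O[C@H]1CC[C@@](C=O)(C)[C@@H](CC(=O)CC)C1(C)C | intermediate
13 | 3-bromofuran | Brc1ccoc1 | starting material
14 | 3-bromo-2-lithiofuran | [Li]c1occc1Br | intermediate
15 | 3-bromo-2-(trimethylsilyl)furan | C[Si](C)(C)c1occc1Br | intermediate
16 | oxirane | C1CO1 | starting material
17 | 3-lithio-2-(trimethylsilyl)furan | C[Si](C)(C)c1occc1[Li] | intermediate
18 | 2-[2-(trimethylsilyl)furan-3-yl]ethan-1-ol | C[Si](C)(C)c1occc1CCO | intermediate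
19 | 3-(2-bromoethyl)-2-(trimethylsilyl)furan | C[Si](C)(C)c1occc1CCBr | intermediate
20 | {2-[2-(trimethylsilyl)furan-3-yl]ethyl}magnesium bromide | C[Si](C)(C)c1occc1CC[Mg]Br | intermediate
21 | {2-[2-(trimethylsilyl)furan-3-yl]ethyl}manganese chloride | C[Si](C)(C)c1occc1CC[Mn]Cl | intermediate
22 | 1-[(1S,2S,4S)-4-(tert-butyldimethylsilyloxy)-1,3,3-trimethyl-2-(2-oxobutyl)cyclohexyl]-3-[2-(trimethylsilyl)furan-3-yl]propan-1-ol (C9 carbinol epimers) | CC(C)(C)[Si](C)(C)O[C@H]1CC[C@@](C(O)CCc2ccoc2[Si](C)(C)C)(C)[C@@H](CC(=O)CC)C1(C)C | intermediate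
23 | disilylated enol ether from 22: C9 trimethylsilyl ether and C7–C8 trimethylsilyl enol ether | CC(C)(C)[Si](C)(C)O[C@H]1CC[C@@](C(O[Si](C)(C)C)CCc2ccoc2[Si](C)(C)C)(C)[C@@H](CC(O[Si](C)(C)C)=CC)C1(C)C | intermediate
24 | silylated bromo ketone: C9 trimethylsilyl ether of 25 (C8 bromide epimers) | CC(C)(C)[Si](C)(C)O[C@H]1CC[C@@](C(O[Si](C)(C)C)CCc2ccoc2[Si](C)(C)C)(C)[C@@H](CC(=O)C(C)Br)C1(C)C | intermediate
25 | 1-[(1S,2S,4S)-2-(3-bromo-2-oxobutyl)-4-(tert-butyldimethylsilyloxy)-1,3,3-trimethylcyclohexyl]-3-[2-(trimethylsilyl)furan-3-yl]propan-1-ol (mixture of C8/C9 epimers) | CC(C)(C)[Si](C)(C)O[C@H]1CC[C@@](C(O)CCc2ccoc2[Si](C)(C)C)(C)[C@@H](CC(=O)C(C)Br)C1(C)C | intermediate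
26 | 1-[(1S,2S,4S)-2-(3-bromo-2-oxobutyl)-4-(tert-butyldimethylsilyloxy)-1,3,3-trimethylcyclohexyl]-3-[2-(trimethylsilyl)furan-3-yl]propan-1-one (C8 epimers; key-step precursor) | CC(C)(C)[Si](C)(C)O[C@H]1CC[C@@](C(=O)CCc2ccoc2[Si](C)(C)C)(C)[C@@H](CC(=O)C(C)Br)C1(C)C | intermediate
27 | diiodosamarium C7–C8 enolate of the debrominated diketone | CC(C)(C)[Si](C)(C)O[C@H]1CC[C@@](C(=O)CCc2ccoc2[Si](C)(C)C)(C)[C@@H](CC(O[Sm](I)I)=CC)C1(C)C | intermediate
28 | 3β-(tert-butyldimethylsilyloxy)-9α-hydroxy-16-(trimethylsilyl)-15,16-epoxylabda-13(16),14-dien-7-one (5α-H, 8β-H, 10β-CH3; key-step product) | CC(C)(C)[Si](C)(C)O[C@H]1CC[C@@]2(C)[C@@H](CC(=O)[C@@H](C)[C@]2(O)CCc3ccoc3[Si](C)(C)C)C1(C)C | intermediate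
29 | 3β-(tert-butyldimethylsilyloxy)-16-(trimethylsilyl)-15,16-epoxylabda-13(16),14-diene-7β,9α-diol | CC(C)(C)[Si](C)(C)O[C@H]1CC[C@@]2(C)[C@@H](C[C@H](O)[C@@H](C)[C@]2(O)CCc3ccoc3[Si](C)(C)C)C1(C)C | intermediate
30 | O-phenyl thionocarbonate of 29 at the 7β oxygen | CC(C)(C)[Si](C)(C)O[C@H]1CC[C@@]2(C)[C@@H](C[C@H](OC(=S)Oc4ccccc4)[C@@H](C)[C@]2(O)CCc3ccoc3[Si](C)(C)C)C1(C)C | intermediate
31 | 3β-(tert-butyldimethylsilyloxy)-16-(trimethylsilyl)-15,16-epoxylabda-13(16),14-dien-9α-ol | CC(C)(C)[Si](C)(C)O[C@H]1CC[C@@]2(C)[C@@H](CC[C@@H](C)[C@]2(O)CCc3ccoc3[Si](C)(C)C)C1(C)C | intermediate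
32 | 3β-(tert-butyldimethylsilyloxy)-9α-hydroxylabd-14-en-16,15-olide (nonconjugated butenolide, C13 epimers) | CC(C)(C)[Si](C)(C)O[C@H]1CC[C@@]2(C)[C@@H](CC[C@@H](C)[C@]2(O)CCC3C=COC3=O)C1(C)C | intermediate
33 | 3β-(tert-butyldimethylsilyloxy)-9α-hydroxylabd-13-en-16,15-olide | CC(C)(C)[Si](C)(C)O[C@H]1CC[C@@]2(C)[C@@H](CC[C@@H](C)[C@]2(O)CCC3=CCOC3=O)C1(C)C | intermediate
34 | 3β,9α-dihydroxylabd-13-en-16,15-olide | O[C@H]1CC[C@@]2(C)[C@@H](CC[C@@H](C)[C@]2(O)CCC3=CCOC3=O)C1(C)C | intermediate
35 | 3β-acetoxy-9α-hydroxylabd-13-en-16,15-olide = [(2S,4aS,5R,6R,8aS)-5-hydroxy-1,1,4a,6-tetramethyl-5-[2-(2-oxo-2,5-dihydrofuran-3-yl)ethyl]decahydronaphthalen-2-yl] acetate | CC(=O)O[C@H]1CC[C@@]2(C)[C@@H](CC[C@@H](C)[C@]2(O)CCC2=CCOC2=O)C1(C)C | target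

Step count

Total: 20 steps. Longest linear sequence: 17 steps (steps 1–7 and 11–20); steps 8–10 make the side-chain bromide 19.

Steps most likely to fail

Step 14. The samarium enolate may be protonated before it reaches the hindered C9 carbonyl (net debromination), or ring closure may proceed without the metal bridge and erode facial selectivity at C9. The fallback sets out from 26 and returns at 28. Reductive silylation of the bromo ketone with Zn dust and TMSCl (TMEDA, Et2O) should give, regiospecifically, the C7–C8 trimethylsilyl enol ether of the diketone F1. A TiCl4-mediated intramolecular Mukaiyama aldol (CH2Cl2, −78 °C) onto the C9 ketone would then close ring B through a Lewis-acid pathway that needs no reducing metal.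

Step 7. Facial control at the new quaternary C10 may be incomplete because two chair arrangements compete, and the amine may go on to promote aldol condensation between C8 and C9 after ring closure. The fallback sets out from 7 and returns at 12. The acetal is hydrolysed (p-TsOH, acetone/H2O) to (5S)-5-[(tert-butyldimethylsilyl)oxy]-2,6,6-trimethyloct-7-enal F2. TBSOTf/Et3N converts the aldehyde into its tert-butyldimethylsilyl enol ether F3. Cross-metathesis with 8 (second-generation Hoveyda–Grubbs catalyst) gives the enone enol ether F4. TiCl4 (CH2Cl2, −78 °C) then effects an intramolecular Mukaiyama–Michael closure. That closure generates only the C6–C7 enolate, which cannot reach the aldehyde, so aqueous work-up should give 12 without follow-up aldol.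

Step 5. Metathesis at the vinyl group, shielded by the adjacent quaternary carbon and silyl ether, may be too slow, so the catalyst decays before conversion. The fallback sets out from 7 and returns at 9. Oxidative cleavage of the vinyl group (OsO4 catalytic, NaIO4, 2,6-lutidine, dioxane/H2O) gives the non-enolisable aldehyde (3S)-3-[(tert-butyldimethylsilyl)oxy]-6-(1,3-dioxolan-2-yl)-2,2-dimethylheptanal F5. Horner–Wadsworth–Emmons olefination with diethyl (2-oxobutyl)phosphonate (NaH, THF) then builds the E-enone.

Further compounds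

F1 | step 14 | C7–C8 trimethylsilyl enol ether of 1-[(1S,2S,4S)-4-(tert-butyldimethylsilyloxy)-1,3,3-trimethyl-2-(2-oxobutyl)cyclohexyl]-3-[2-(trimethylsilyl)furan-3-yl]propan-1-one | CC(C)(C)[Si](C)(C)O[C@H]1CC[C@@](C(=O)CCc2ccoc2[Si](C)(C)C)(C)[C@@H](CC(O[Si](C)(C)C)=CC)C1(C)C
F2 | step 7 | (5S)-5-[(tert-butyldimethylsilyl)oxy]-2,6,6-trimethyloct-7-enal | C=CC(C)(C)[C@@H](O[Si](C)(C)C(C)(C)C)CCC(C)C=O
F3 | step 7 | tert-butyldimethylsilyl enol ether of F2 (1-silyloxy-2-methylalk-1-ene terminus) | C=CC(C)(C)[C@@H](O[Si](C)(C)C(C)(C)C)CCC(C)=CO[Si](C)(C)C(C)(C)C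
F4 | step 7 | (E,7S)-7,11-bis[(tert-butyldimethylsilyl)oxy]-6,6,10-trimethylundeca-4,10-dien-3-one | CCC(=O)/C=C/C(C)(C)[C@@H](O[Si](C)(C)C(C)(C)C)CCC(C)=CO[Si](C)(C)C(C)(C)C
F5 | step 5 | (3S)-3-[(tert-butyldimethylsilyl)oxy]-6-(1,3-dioxolan-2-yl)-2,2-dimethylheptanal | O=CC(C)(C)[C@@H](O[Si](C)(C)C(C)(C)C)CCC(C)C1OCCO1
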